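**Retrosynthetic overview**

1. Locants O1, C2, C3, C3a, C4, O5, C6, C7, C7a are those of the 2,3-dihydro-4H-furo[3,2-c]pyran-4-one core and denote the same atoms in every precursor; ring A = hydroxypyranone on C3, ring B = fused pyranone, ring C = dihydrofuran.
2. Enabling feature: C3a carries two acyl-level carbons, C4 (the C=O of ring B) and C7a (the ring-fusion carbon bonded to O1). The unit O1–C7a=C3a–C4(=O)–O5 is therefore a malonate in disguise, and C7a can enter as an ester carbonyl. In the precursor, C3–H lies between an aryl ketone and ring A and is labile.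
3. Ring C is closed first, as a γ-lactone, through the O1–C7a bond: asymmetric transfer hydrogenation of the stereorandom keto malonate 7 with dynamic kinetic resolution and in situ lactonization sets C2 and C3 (cis) in one operation.
4. Ring B is closed last, on that lactone: ketene acetal triflate at C7a, Sonogashira coupling (C7a–C7), gold-catalysed 6-endo-dig lactonization of the tert-butyl enynoate (O5–C6); then the five benzyl ethers are cleaved.
5. Compound 7 comes from ring A (triacetic acid lactone) by dienolate acylation with a benzoate and bromination/malonate alkylation (C3–C3a). Ring order: A (bought), C (step 4), B (step 7).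

Key step: step 4

Assumption: the target is the 2,3-cis isomer, (2R,3S); the malonate-derived centre of 9 needs no control because it becomes sp2 in step 6.

**Step 1**
Reactants: 1 4-hydroxy-6-methyl-2H-pyran-2-one
Product: 2 4-(benzyloxy)-6-methyl-2H-pyran-2-one
Conditions: BnBr, K2CO3, DMF, 60 °C
Reagents that add atoms: benzyl bromide, BrCc1ccccc1
Why: The 4-OH of 1 is a vinylogous carboxylic acid, and its potassium salt should be benzylated on that oxygen (Williamson ether synthesis).

**Step 2**
Reactants: 2 4-(benzyloxy)-6-methyl-2H-pyran-2-one; 3 methyl 3,4-bis(benzyloxy)benzoate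
Product: 4 4-(benzyloxy)-6-{2-[3,4-bis(benzyloxy)phenyl]-2-oxoethyl}-2H-pyran-2-one
Conditions: LiN(SiMe3)2 (2.2 equiv), THF, −78 °C; 3, −78 to 0 °C; then 1 M HCl
Reagents that add atoms: none
Why: The 6-methyl group is the vinylogous α-position of the pyranone; its lithium dienolate should add to the ester, and the second equivalent of base stores the more acidic product as its enolate (crossed Claisen condensation of a vinylogous ester enolate).

**Step 3**
Reactants: 4 4-(benzyloxy)-6-{2-[3,4-bis(benzyloxy)phenyl]-2-oxoethyl}-2H-pyran-2-one; 5 tert-butyl methyl propanedioate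
Product: 7 1-tert-butyl 3-methyl 2-{2-[3,4-bis(benzyloxy)phenyl]-1-[4-(benzyloxy)-2-oxo-2H-pyran-6-yl]-2-oxoethyl}propanedioate (all stereoisomers), via bromo ketone 6 (not isolated)
Conditions: NaH (1.0 equiv), THF, 0 °C; NBS (1.0 equiv), −20 °C; then sodium salt of 5 (5, NaH, THF), 0 °C to rt; 1 M HCl
Reagents that add atoms: N-bromosuccinimide, O=C1CCC(=O)N1Br (supplies the bromine of 6; no atom of it remains in 7)
Why: Bromination of the preformed enolate is confined to the doubly activated methylene, and the soft malonate anion should displace the activated secondary bromide by SN2 (malonic ester alkylation); both new stereocentres are left uncontrolled because both epimerise in step 4.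

**Step 4**
Reactants: 7 1-tert-butyl 3-methyl 2-{2-[3,4-bis(benzyloxy)phenyl]-1-[4-(benzyloxy)-2-oxo-2H-pyran-6-yl]-2-oxoethyl}propanedioate
Product: 9 tert-butyl (3S,4S,5R)-5-[3,4-bis(benzyloxy)phenyl]-4-[4-(benzyloxy)-2-oxo-2H-pyran-6-yl]-2-oxooxolane-3-carboxylate, via hydroxy diester 8 (not isolated)
Conditions: RuCl[(R,R)-TsDPEN](p-cymene) (2 mol %), HCO2H/Et3N (5:2), DMF, 40 °C
Reagents that add atoms: none
Why: The ruthenium hydride formed from the catalyst and formate transfers hydride, and the ligand NH a proton, to the aryl ketone of 7 through the six-membered outer-sphere transition state, while C3–H (between the aryl ketone and ring A) and the malonate C–H exchange through their enols, so that all stereoisomers of 7 drain through the fastest-reacting one and the carbinol 8 then acylates itself on the methyl ester. The closest known reaction type is the dynamic kinetic asymmetric transfer hydrogenation of racemic α-substituted keto esters with in situ lactonization to substituted γ-butyrolactones. Ring C closes at the lactone oxidation level by 5-exo-trig attack of O1 on the ester carbonyl that becomes C7a, with loss of methanol. C2 is set by the catalyst (the (R,R) ligand holds the aryl group against the cymene ring and delivers hydride to the face that gives the R carbinol); C3 is set by substrate control within the resolution (Felkin–Anh: hydride enters anti to the pyranonyl group as the large α-substituent, which gives the OH/pyranonyl syn relationship that becomes 2,3-cis in the ring); the malonate carbon should settle trans to ring A and is erased in step 6. The step needs chemoselectivity for the aryl ketone over pyranone, esters and benzyl ethers (carbonyl-specific hydride transfer), lactonization on the methyl rather than the tert-butyl ester (sterics), and epimerisation at C3 faster than reduction (the doubly activated C3–H).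

**Step 5**
Reactants: 10 3,4-bis(benzyloxy)benzaldehyde
Product: 11 1,2-bis(benzyloxy)-4-ethynylbenzene
Conditions: dimethyl (1-diazo-2-oxopropyl)phosphonate, K2CO3, MeOH, rt
Reagents that add atoms: dimethyl (1-diazo-2-oxopropyl)phosphonate, CC(=O)C(=[N+]=[N-])P(=O)(OC)OC
Why: Methanolysis of the reagent releases the diazomethylphosphonate anion, which should convert the non-enolisable aldehyde into the terminal alkyne (Seyferth–Gilbert homologation, Ohira–Bestmann variant).

**Step 6**
Reactants: 9 tert-butyl (3S,4S,5R)-5-[3,4-bis(benzyloxy)phenyl]-4-[4-(benzyloxy)-2-oxo-2H-pyran-6-yl]-2-oxooxolane-3-carboxylate; 11 1,2-bis(benzyloxy)-4-ethynylbenzene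
Product: 13 tert-butyl (4S,5R)-5-[3,4-bis(benzyloxy)phenyl]-2-{[3,4-bis(benzyloxy)phenyl]ethynyl}-4-[4-(benzyloxy)-2-oxo-2H-pyran-6-yl]-4,5-dihydrofuran-3-carboxylate, via ketene acetal triflate 12 (not isolated)
Conditions: NaH (1.05 equiv), THF, 0 °C; PhNTf2, 0 °C to rt; then 11, Pd(PPh3)2Cl2 (5 mol %), CuI (copper iodide, 10 mol %), Et3N, rt
Reagents that add atoms: N-phenylbis(trifluoromethanesulfonimide), O=S(=O)(N(c1ccccc1)S(=O)(=O)C(F)(F)F)C(F)(F)F (supplies the triflyl group of 12; no atom of it remains in 13)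
Why: NaH removes only the malonate-type C3a–H, so C2 and C3 are not touched; O-sulfonylation of the enolate on the lactone oxygen (the tert-butyl ester oxygen is shielded) should give the lactone-derived ketene acetal triflate, and this β-sulfonyloxy acrylate should couple with 11 so that the carbonyl oxygen of C7a is exchanged for C7 while O1–C7a stays intact (enol triflate formation, then Sonogashira coupling).

**Step 7**
Reactants: 13 tert-butyl (4S,5R)-5-[3,4-bis(benzyloxy)phenyl]-2-{[3,4-bis(benzyloxy)phenyl]ethynyl}-4-[4-(benzyloxy)-2-oxo-2H-pyran-6-yl]-4,5-dihydrofuran-3-carboxylate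
Product: 14 (2R,3S)-2,6-bis[3,4-bis(benzyloxy)phenyl]-3-[4-(benzyloxy)-2-oxo-2H-pyran-6-yl]-2,3-dihydro-4H-furo[3,2-c]pyran-4-one
Conditions: [(t-Bu)2(2-biphenylyl)P]Au(NCMe)SbF6 (5 mol %), CH2Cl2, 0 °C to rt
Reagents that add atoms: none
Why: Cationic monovalent gold activates the alkyne, the ester carbonyl oxygen should attack the aryl-bearing alkyne carbon in the 6-endo-dig sense (favoured by the electron-rich aryl group), and loss of 2-methylpropene with protodeauration gives ring B under neutral conditions (gold-catalysed cycloisomerisation of a tert-butyl enynoate to a 2-pyranone); no stereocentre is involved.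

**Step 8**
Reactants: 14 (2R,3S)-2,6-bis[3,4-bis(benzyloxy)phenyl]-3-[4-(benzyloxy)-2-oxo-2H-pyran-6-yl]-2,3-dihydro-4H-furo[3,2-c]pyran-4-one
Product: 15 (2R,3S)-2,6-bis(3,4-dihydroxyphenyl)-3-(4-hydroxy-2-oxo-2H-pyran-6-yl)-2,3-dihydro-4H-furo[3,2-c]pyran-4-one
Conditions: H2 (1 atm), Pd/C (10 wt % Pd), EtOAc/THF, rt
Reagents that add atoms: none
Why: Hydrogenolysis of the four aryl benzyl ethers and the vinylogous benzyl ester is neutral, so the cis stereocentres, which are labile to acid (ionisation of C2–O1) and to base (deprotonation at C3), should survive (catalytic hydrogenolysis).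

**Compound list**

1 | 4-hydroxy-6-methyl-2H-pyran-2-one | Cc1cc(O)cc(=O)o1 | starting material
2 | 4-(benzyloxy)-6-methyl-2H-pyran-2-one | Cc1cc(OCc2ccccc2)cc(=O)o1 | intermediate
3 | methyl 3,4-bis(benzyloxy)benzoate | COC(=O)c1ccc(OCc2ccccc2)c(OCc2ccccc2)c1 | starting material
4 | 4-(benzyloxy)-6-{2-[3,4-bis(benzyloxy)phenyl]-2-oxoethyl}-2H-pyran-2-one | O=C(Cc1cc(OCc2ccccc2)cc(=O)o1)c1ccc(OCc2ccccc2)c(OCc2ccccc2)c1 | intermediate
5 | tert-butyl methyl propanedioate | COC(=O)CC(=O)OC(C)(C)C | starting material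
6 | 4-(benzyloxy)-6-{2-[3,4-bis(benzyloxy)phenyl]-1-bromo-2-oxoethyl}-2H-pyran-2-one (racemic) | O=C(C(Br)c1cc(OCc2ccccc2)cc(=O)o1)c1ccc(OCc2ccccc2)c(OCc2ccccc2)c1 | intermediate
7 | 1-tert-butyl 3-methyl 2-{2-[3,4-bis(benzyloxy)phenyl]-1-[4-(benzyloxy)-2-oxo-2H-pyran-6-yl]-2-oxoethyl}propanedioate (all stereoisomers, interconverting) | COC(=O)C(C(=O)OC(C)(C)C)C(c1cc(OCc2ccccc2)cc(=O)o1)C(=O)c1ccc(OCc2ccccc2)c(OCc2ccccc2)c1 | intermediate
8 | 1-tert-butyl 3-methyl 2-{(1S,2R)-2-[3,4-bis(benzyloxy)phenyl]-1-[4-(benzyloxy)-2-oxo-2H-pyran-6-yl]-2-hydroxyethyl}propanedioate (epimers at the malonate carbon) | O=c1cc(OCc2ccccc2)cc([C@@H](C(C(=O)OC)C(=O)OC(C)(C)C)[C@@H](O)c2ccc(OCc3ccccc3)c(OCc3ccccc3)c2)o1 | intermediate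
9 | tert-butyl (3S,4S,5R)-5-[3,4-bis(benzyloxy)phenyl]-4-[4-(benzyloxy)-2-oxo-2H-pyran-6-yl]-2-oxooxolane-3-carboxylate (4,5-cis, 3,4-trans; C3 epimerisable) | O=c1cc(OCc2ccccc2)cc([C@H]2[C@H](C(=O)OC(C)(C)C)C(=O)O[C@H]2c2ccc(OCc3ccccc3)c(OCc3ccccc3)c2)o1 | intermediate
10 | 3,4-bis(benzyloxy)benzaldehyde | O=Cc1ccc(OCc2ccccc2)c(OCc2ccccc2)c1 | starting material
11 | 1,2-bis(benzyloxy)-4-ethynylbenzene | C#Cc1ccc(OCc2ccccc2)c(OCc2ccccc2)c1 | intermediate
12 | tert-butyl (4S,5R)-5-[3,4-bis(benzyloxy)phenyl]-4-[4-(benzyloxy)-2-oxo-2H-pyran-6-yl]-2-{[(trifluoromethyl)sulfonyl]oxy}-4,5-dihydrofuran-3-carboxylate | O=c1cc(OCc2ccccc2)cc([C@H]2C(C(=O)OC(C)(C)C)=C(OS(=O)(=O)C(F)(F)F)O[C@H]2c2ccc(OCc3ccccc3)c(OCc3ccccc3)c2)o1 | intermediate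
13 | tert-butyl (4S,5R)-5-[3,4-bis(benzyloxy)phenyl]-2-{[3,4-bis(benzyloxy)phenyl]ethynyl}-4-[4-(benzyloxy)-2-oxo-2H-pyran-6-yl]-4,5-dihydrofuran-3-carboxylate | O=c1cc(OCc2ccccc2)cc([C@H]2C(C(=O)OC(C)(C)C)=C(C#Cc3ccc(OCc4ccccc4)c(OCc4ccccc4)c3)O[C@H]2c2ccc(OCc3ccccc3)c(OCc3ccccc3)c2)o1 | intermediate
14 | (2R,3S)-2,6-bis[3,4-bis(benzyloxy)phenyl]-3-[4-(benzyloxy)-2-oxo-2H-pyran-6-yl]-2,3-dihydro-4H-furo[3,2-c]pyran-4-one | O=c1cc(OCc2ccccc2)cc([C@H]2c3c(cc(-c4ccc(OCc5ccccc5)c(OCc5ccccc5)c4)oc3=O)O[C@H]2c2ccc(OCc3ccccc3)c(OCc3ccccc3)c2)o1 | intermediate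
15 | (2R,3S)-2,6-bis(3,4-dihydroxyphenyl)-3-(4-hydroxy-2-oxo-2H-pyran-6-yl)-2,3-dihydro-4H-furo[3,2-c]pyran-4-one | O=c1cc(O)cc([C@H]2c3c(cc(-c4ccc(O)c(O)c4)oc3=O)O[C@H]2c2ccc(O)c(O)c2)o1 | target

**Step count and risks**

Total step count: 8. Longest linear sequence: 7 steps (1, 2, 3, 4, 6, 7, 8); step 5 is a side branch.

Step 4. What may go wrong: the resolving hydride transfer loses its Felkin–Anh preference, because the branched malonyl group competes with the pyranonyl group for the anti position, so that the 4,5-trans lactone forms; or reduction outruns the epimerisation of C3. The fallback sets out from 7 and returns at 9, and installs the C3 configuration afterwards under cyclic control. Reduction of 7 as in step 4 still fixes the catalyst-controlled carbinol centre and should give, after lactonization, mainly tert-butyl (4R,5R)-5-[3,4-bis(benzyloxy)phenyl]-4-[4-(benzyloxy)-2-oxo-2H-pyran-6-yl]-2-oxooxolane-3-carboxylate F1; any cis isomer is carried along. Selenenylation of its malonate-type enolate (NaH, PhSeBr, THF, −78 °C) should give tert-butyl (5R)-5-[3,4-bis(benzyloxy)phenyl]-4-[4-(benzyloxy)-2-oxo-2H-pyran-6-yl]-2-oxo-3-(phenylselanyl)oxolane-3-carboxylate F2. Oxidation (H2O2, CH2Cl2, 0 °C) with syn-elimination of the selenoxide should give the butenolide tert-butyl (5S)-5-[3,4-bis(benzyloxy)phenyl]-4-[4-(benzyloxy)-2-oxo-2H-pyran-6-yl]-2-oxo-2,5-dihydrofuran-3-carboxylate F3, in which the carbinol centre is spatially unchanged and only its descriptor differs. Conjugate reduction of this alkylidene-malonate-type alkene with the Hantzsch ester (diethyl 2,6-dimethyl-1,4-dihydropyridine-3,5-dicarboxylate, CH2Cl2, rt) is neutral, so the carbinol centre should not be lost through the hydroxyfuran tautomer. Hydride should add to C3 on the face anti to the aryl group on C2 and return 9.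

Step 6. What may go wrong: sulfonylation at the ester oxygen instead of the lactone oxygen, or hydrolysis of the ketene acetal triflate before oxidative addition. The fallback sets out from 9 and 11 and returns at 13; it uses an isolable phosphate and a tin partner. Compound 9 with NaH and (PhO)2P(O)Cl (THF, 0 °C) should give the ketene acetal phosphate tert-butyl (4S,5R)-5-[3,4-bis(benzyloxy)phenyl]-4-[4-(benzyloxy)-2-oxo-2H-pyran-6-yl]-2-[(diphenoxyphosphoryl)oxy]-4,5-dihydrofuran-3-carboxylate F4, which can be purified. Compound 11 with n-BuLi and Bu3SnCl (THF, −78 °C) should give tributyl{[3,4-bis(benzyloxy)phenyl]ethynyl}stannane F5. Stille coupling of the two (Pd(PPh3)4, LiCl, THF, 60 °C) should give 13.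

Step 8. What may go wrong: hydrogenolysis of the benzylic C2–O1 bond (O1 is a vinylogous carboxylate leaving group) competes with debenzylation and opens ring C. The fallback sets out from 14 and returns at 15. It replaces reduction by Lewis-acid dealkylation with a cation scavenger (BCl3, pentamethylbenzene, CH2Cl2, −78 °C, then MeOH quench). It makes no new compound (F0).

**Further compounds**

F1 | step 4 | tert-butyl (4R,5R)-5-[3,4-bis(benzyloxy)phenyl]-4-[4-(benzyloxy)-2-oxo-2H-pyran-6-yl]-2-oxooxolane-3-carboxylate (4,5-trans, both C3 epimers) | O=c1cc(OCc2ccccc2)cc([C@@H]2C(C(=O)OC(C)(C)C)C(=O)O[C@H]2c2ccc(OCc3ccccc3)c(OCc3ccccc3)c2)o1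
F2 | step 4 | tert-butyl (5R)-5-[3,4-bis(benzyloxy)phenyl]-4-[4-(benzyloxy)-2-oxo-2H-pyran-6-yl]-2-oxo-3-(phenylselanyl)oxolane-3-carboxylate (mixture at C3 and C4) | O=c1cc(OCc2ccccc2)cc(C2C(C(=O)OC(C)(C)C)([Se]c3ccccc3)C(=O)O[C@H]2c2ccc(OCc3ccccc3)c(OCc3ccccc3)c2)o1
F3 | step 4 | tert-butyl (5S)-5-[3,4-bis(benzyloxy)phenyl]-4-[4-(benzyloxy)-2-oxo-2H-pyran-6-yl]-2-oxo-2,5-dihydrofuran-3-carboxylate | O=c1cc(OCc2ccccc2)cc(C2=C(C(=O)OC(C)(C)C)C(=O)O[C@H]2c2ccc(OCc3ccccc3)c(OCc3ccccc3)c2)o1
F4 | step 6 | tert-butyl (4S,5R)-5-[3,4-bis(benzyloxy)phenyl]-4-[4-(benzyloxy)-2-oxo-2H-pyran-6-yl]-2-[(diphenoxyphosphoryl)oxy]-4,5-dihydrofuran-3-carboxylate | O=c1cc(OCc2ccccc2)cc([C@H]2C(C(=O)OC(C)(C)C)=C(OP(=O)(Oc3ccccc3)Oc3ccccc3)O[C@H]2c2ccc(OCc3ccccc3)c(OCc3ccccc3)c2)o1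
F5 | step 6 | tributyl{[3,4-bis(benzyloxy)phenyl]ethynyl}stannane | CCCC[Sn](CCCC)(CCCC)C#Cc1ccc(OCc2ccccc2)c(OCc2ccccc2)c1
F0 | step 8 | none | none
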